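| flask | J | G | remark | time |
|---|---|---|---|---|
| elm | 2.1 M | 13 mol% | run made earlier |  |
| cedar | 1.5 M | 6.5 mol% | run made earlier |  |
| flask | 1.5 M | 13 mol% |  | 15 d |

| run | time / d | Q / % | D / % |
|---|---|---|---|
| elm | 1.04 | 11.0 | 11.4 |
| elm | 1.67 | 13.9 | 7.1 |
| elm | 3.00 | 16.9 | 4.2 |
| elm | 5.00 | 17.4 | 2.0 |
| elm | 8.00 | 15.6 | 0.8 |
| elm | 12.0 | 12.6 | 0 |
| elm | 20.0 | 8.7 | 0 |
| cedar | 1.04 | 10.1 | 12.8 |
| cedar | 2.50 | 14.7 | 5.1 |
| cedar | 5.00 | 16.3 | 1.3 |
| cedar | 10.0 | 14.3 | 0.9 |
| cedar | 20.0 | 8.5 | 0.4 |

(scatter of a reading: 0.3 percentage points)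

- time up to 15 d at which Q stands highest
- the amount of Q, in percent of the J charged, at that time



- Amounts came first. The flask took its charge of J from cedar and its loading from elm, so I multiplied them into c_G = 0.195 M, the concentration of G itself in the solution. A step run by G has a pseudo-first-order rate constant proportional to c_G.
- Elm had 0.273 M and cedar 0.0975 M, so the flask lay between them.
- I first tried c_G as a clock for the peak time. Q read highest at 5.00 d in elm and at 5.00 d in cedar. Scaling elm to the flask gave 7.00 d, but scaling cedar gave 2.50 d. These two ways to one number parted, so the clock cheated: between cedar and elm, a factor of 2.80 in c_G hadn't moved the time of the highest reading on their sampling grids.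
- I therefore kept that time, within the spacing of the readings, and placed the height on c_G. Between the highest readings, 16.3% and 17.4%, my line gave the flask 16.9%.
- The forecast said 16.9% at 4.9 d, since “its absolute catalyst level lies between theirs”. My line stands on that same ground, so their closeness was no check.
- The flask gave 17.1% at 4.51 d, and the forecast held.

    D + G ⇌ Z + G, rate k1*[G]*[D] forward; the back reaction follows from the equilibrium constant (K = 1.40, k = 0.00200 M⁻¹ min⁻¹)
    Z + G ⇌ J + G, rate k2*[G]*[Z] forward; the back reaction follows from the equilibrium constant (k = 0.00160 M⁻¹ min⁻¹)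
    J + G ⇌ D + G, rate k3*[J]*[G] forward; the back reaction follows from the equilibrium constant (K = 0.710, k = 0.0140 M⁻¹ min⁻¹)
    D ⇌ Q (K = 8.30, k = 4.20 × 10⁻⁴ min⁻¹)
    D → L (k = 0.00140 min⁻¹)

- At 4.51 d the flask also held L at 71.6%, which the Q figure doesn't show, so L was the amount to watch. Taking away the reaction of D to L lifted the highest Q from 17.1% to 65.8%, the largest single effect among those tested. G stands nowhere in that step, whereas the flask's c_G of 0.195 M gave J a forward half-life of 0.176 d.
- With 3.2 mol% of G, the neighbour's c_G was 0.0480 M, below cedar's. That stretched J's forward half-life to 0.716 d, so I expected a lower peak and more J left over.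
- The neighbour flask reached 15.9% and kept 0.93% of J at 15.0 d, against 0.50% in the flask.

(Readings and results were computed with made-up constants, noise included.)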